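In a one-step world every starting material that reacts becomes target. Starting material is the limiting reagent here, at 1.30 equivalents of coupling partner, so the target should reach the whole charge.

| flask | starting material | coupling partner | remark | time |
|---|---|---|---|---|
| spring | 42 mM | 54.6 mM | run made earlier |  |
| autumn | 42 mM | 76 mM | run made earlier |  |
| dusk | 42 mM | 120 mM | run made earlier |  |
| beta | 42 mM (fed, over 15 s) | 54.6 mM | all else is in the flask from the start; the feed brings no volume worth counting | 3.0 min |
| epsilon | 42 mM | 54.6 mM | everything together at the start | 3.0 min |
| theta | 42 mM (fed, over 2.5 min) | 54.6 mM | all else is in the flask from the start; the feed brings no volume worth counting | 3.0 min |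
| alpha | 42 mM | 54.6 mM (fed, over 2.5 min) | all else is in the flask from the start; the feed brings no volume worth counting | 3.0 min |
| eta | 42 mM | 54.6 mM (in portions, 2, over 2.5 min) | first portion at the start, last at 2.5 min | 3.0 min |

spring run (percent of the starting material charged)

| time / s | target / % |
|---|---|
| 10.0 | 3 |
| 15.0 | 9 |
| 25.0 | 16 |
| 40.0 | 35 |
| 60.0 | 47 |
| 120 | 49 |

autumn run (percent of the starting material charged)

| time / min | target / % |
|---|---|
| 0.167 | 6 |
| 0.500 | 49 |
| 0.833 | 57 |
| 1.33 | 62 |
| 2.00 | 61 |
| 2.50 | 63 |

dusk run (percent of the starting material charged)

| time / min | target / % |
|---|---|
| 0.200 | 38 |
| 0.333 | 68 |
| 0.500 | 72 |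
| 0.833 | 72 |
| 1.33 | 71 |
| 2.50 | 70 |

(each reading ± 2 percentage points)

- what was read earlier has a scatter of 2 percentage points, one standard deviation

- which flask leads in amount of target, in percent of the starting material charged ("all alike" within 1.5 percentage points) (beta / epsilon / theta / alpha / eta / all alike)
- how much target is there at the end, in percent of the starting material charged: beta
- how much target is there at the end, in percent of the starting material charged: epsilon
- how much target is there at the end, in percent of the starting material charged: theta
- how much target is there at the end, in percent of the starting material charged: alpha
- how much target is there at the end, in percent of the starting material charged: eta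

The runs do otherwise. Dusk levels at 70%, so a second, unseen route takes the rest.

We set even odds between the routes as the zero of our scale. Let K be the partner level that gives even odds. Dusk then gives K = 51.4 mM, and N, the charged partner over K, is 1.06 for these flasks. The target's share is N over one plus N. That gives 51.5% for spring, against a reading of 49%. For autumn it gives 59.6%, against 63%. The scatter is 2 percentage points, so N holds for these runs.

But one number is not enough. Every run held starting material at 42 mM, so N cannot see a feed. We therefore assume that the lost route takes two starting material, so that the target's odds improve as the standing level falls.

Let T be the 60.0 s by which spring has nearly stopped. Theta's feed lasts longer, at 2.5 min, so we reckon its level is lower by tf/T. Our odds number Ω, N times the larger of one and the feed time over T, is then 2.65 for theta, a share of 72.6%.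

Epsilon stays at N. Alpha and eta start with about half the partner or less, which gives 34.6%. We take that as a high mark, because spring's slow start (a reading of 3% at 10.0 s) is not in the number.

The forecast names theta as leader but puts it at 51%, beside 50% for beta, 49% for epsilon, 23% for alpha and 32% for eta, on the ground that “Feeding starting material changes little”, and there it parts from our reckoning.

Theta leads with 79.3%, ahead of beta at 53.8%, epsilon at 49.5%, eta at 27.7% and alpha at 14.7%.

    starting material + coupling partner + target → 2 target (k = 111 /M²/s)
    starting material + coupling partner → target (k = 0.0160 /M/s)
    2 starting material → homo dimer (k = 0.496 /M/s)

Theta's homo dimer ends at 20.0%, so the target's odds in theta are 3.96, above our Ω. Free starting material in theta stood at 19.5% of the charge at 1.50 min. Beta's feed is shorter than T, at 15 s, so its Ω stays at 1.06, a share of 51.5%, and beta ends at 53.8%.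

(The earlier runs and the new flask were computed for an exercise.)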